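The amounts come first: the Rgt charge is 70.0% of the Sbt charge, less than the Sbt that Tsp can leave, so Rgt is the limiting reagent and Pdt in the long run stays below 70.0%. How fast the flask approaches that end is the open question.

Sbt 0.40 M; Rgt 0.280 M (fed, over 40 min); Tsp 0.0200 M; Cat 44 mM; time 80 min; the fed solution adds 1.0 times the starting volume

    Sbt + Rgt + Cat → Cat + Pdt (k1 = 2.8 /M²/min)
    Sbt + Tsp → Sid (k2 = 0.32 /M/min)
    Sbt + Pdt ⇌ Int, settled at all times (K3 = 2.9 /M)
    Rgt + Pdt → Sid2 (k4 = 0.032 /M/min)

- a species is counted by the Sbt in it: one Int counts as two
- amounts and yields of Pdt count Int too
- charges are per starting volume, the dose included; the dosed solution carries all of it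
- in an amount of Pdt, one Int counts as one Pdt
- the reaction counts as stopped when no species that holds the Sbt changes by six tenths of a point or more over the second half of the time
- what has gone from Sbt into another species counts as reacted, even if it can come back
- run time (flask): 80 min

- which holds at 80 min: what has brought the reaction to rest, or that it has not come to rest (it is still moving / Rgt has run out first / no working catalyst is left / all of Sbt has reacted)
- share of the Sbt used up at 80 min
- Pdt at 80 min, in percent of the Sbt charged
- Sid2 at 80 min, in percent of the Sbt charged
- amount of Pdt if the flask were left three thousand times as long, in percent of the Sbt charged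

I order the events by time. First comes Int, which is kept at balance with Sbt and Pdt and adds no time of its own. Next comes Tsp, whose lifetime against c_Sbt at the start is 7.81 min, shorter than the feed, so I count its charge, 5.00% of the Sbt, as gone early. Then comes the feed, which gives a portion of Rgt a mean stay of 60.0 min. I treat the decay of Rgt as pseudo-first-order and name its lifetime in the full flask: one over the first step's constant times c_Cat and c_Sbt, both diluted by the added volume, with c_Sbt taken as the charge less Tsp and less half the Rgt charge, 135 min. The stay is shorter than this, so I reckon that 64.2% of the Rgt remains, and my answer is: it is still moving. The last rung is the loss of Rgt on Pdt: even with the whole Rgt charge as Pdt, its time is 223 min, longer than the other times on my ladder, so I drop it for the asked time. Pdt then comes to 25.1% of the Sbt, and my reckoning stops there.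

The forecast answers "it is still moving", with 43% of the Sbt used, 28.8% Pdt (above my figure), 2.6% Sid2, and 45% Pdt in the long run, the last on the ground that “Rgt runs out before Sbt does”.

The simulated flask answers "it is still moving", with 43.3% of the Sbt used, 28.8% Pdt, 2.44% Sid2, and 44.9% Pdt in the long run. At 80.0 min this flask holds 52% of its Rgt charge, less than my 64.2%. Kept unchanged, my lifetime leaves 0.313% of the Rgt at 800 min, and this flask then holds 0.450%.

In a second flask, with 0.68 M of Sbt and the other charges and the time held, the lifetime becomes 62.4 min, which gives Pdt at 25.4% of its Sbt. The simulation of that flask gives 24.8% Pdt.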